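**Plan**

1. The target is 6-(3-hydroxy-3-methylbutyl)kaempferol. The retrosynthesis cuts, in this order: the four O–benzyl bonds, the C3–OH bond, the C2=C3 bond of ring C, the C3–C4 bond (acid chloride plus Ph3P=CH2), the O1–C2 ester bond, the C4–C4a bond (formyl group), the phenol C–O bond (from C–Br), the side-chain C–C bonds (Grignard, Wittig) and two aryl C–O bonds (from C–F).
2. Enabling feature: in ring C, C2 is at the ester oxidation level (bonded to O1 and ring B) and C3 lies alpha to the C4 ketone. The C2=C3 bond is therefore the olefination of an aryl ester carbonyl by an acyl ylide held ortho to it on ring A.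
3. Forward order: ring A is bought as 4-bromo-2,6-difluorobenzaldehyde, whose formyl carbon becomes the benzylic carbon of the side chain (steps 1–5). Then follow Br to OH, ortho-formylation, aroylation (brings in ring B), oxidation and ylide formation. Ring C is closed last (step 11), followed by C3 hydroxylation and global debenzylation.
4. Regiochemistry: phenol 11 is mirror-symmetric and its only hydroxyl is para to the side chain, so both ortho positions are the same and only the 6-substituted flavone can arise.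
5. Stereochemistry: the target has no stereocentre. The E alkene of step 2 is removed by hydrogenation, so nothing needs control.
6. Remark on the chemistry: compounds 1, 2, 5, 14 and 17 are taken as purchased. The tertiary alcohol and the phenols are carried as benzyl ethers so that the last step is a neutral hydrogenolysis. Acid is never applied once a free tertiary alcohol and a free neighbouring phenol coexist, since they could close to a 2,2-dimethylchroman.

Key step: step 11

**Route**

Step 1
Reactants: 1 4-bromo-2,6-difluorobenzaldehyde; 2 benzyl alcohol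
Product: 4 2,6-bis(benzyloxy)-4-bromobenzaldehyde, via monofluoro aldehyde 3 (not isolated)
Conditions: BnOH (2.2 equiv), NaH (2.3 equiv), THF/DMF, 0 °C to 40 °C
Reagents that add atoms: benzyl alcohol (second equivalent), OCc1ccccc1
Why: Twofold nucleophilic aromatic substitution (SNAr): both fluorides sit ortho to the formyl group and are displaced by sodium benzyloxide, one equivalent each, far faster than the bromide, and the ring with two alkoxy groups is then too electron-rich for the bromide to follow.

Step 2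
Reactants: 4 2,6-bis(benzyloxy)-4-bromobenzaldehyde; 5 ethyl (triphenylphosphoranylidene)acetate
Product: 6 ethyl (2E)-3-[2,6-bis(benzyloxy)-4-bromophenyl]prop-2-enoate
Conditions: toluene, 100 °C
Reagents that add atoms: none
Why: Wittig olefination with a stabilised ylide, which tolerates the hindered, electron-rich aldehyde on heating and should give the E enoate (the geometry does not matter because the double bond is hydrogenated next).

Step 3
Reactants: 6 ethyl (2E)-3-[2,6-bis(benzyloxy)-4-bromophenyl]prop-2-enoate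
Product: 7 ethyl 3-[2,6-bis(benzyloxy)-4-bromophenyl]propanoate
Conditions: H2 (4 bar), RhCl(PPh3)3 (5 mol %), THF/EtOH 1:1, 45 °C
Reagents that add atoms: none
Why: Homogeneous hydrogenation with RhCl(PPh3)3 should saturate the disubstituted conjugated C=C bond while leaving untouched the aryl bromide and the benzyl ethers, which heterogeneous palladium would attack.

Step 4
Reactants: 7 ethyl 3-[2,6-bis(benzyloxy)-4-bromophenyl]propanoate
Product: 9 4-[2,6-bis(benzyloxy)-4-bromophenyl]-2-methylbutan-2-ol, via methyl ketone 8 (not isolated)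
Conditions: MeMgBr (3.2 equiv), THF, 0 °C to rt; aq. NH4Cl
Reagents that add atoms: methylmagnesium bromide (two equivalents are incorporated), C[Mg]Br
Why: Double Grignard addition to an ester: the first equivalent gives the methyl ketone, which is more electrophilic than the ester and takes up the second equivalent to give the tertiary alcohol, while the aryl bromide does not exchange with MeMgBr at this temperature.

Step 5
Reactants: 9 4-[2,6-bis(benzyloxy)-4-bromophenyl]-2-methylbutan-2-ol
Product: 10 1,3-bis(benzyloxy)-2-[3-(benzyloxy)-3-methylbutyl]-5-bromobenzene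
Conditions: NaH, BnBr, Bu4NI (cat.), DMF, 0 °C to 45 °C
Reagents that add atoms: benzyl bromide, BrCc1ccccc1
Why: Williamson ether synthesis on the sodium alkoxide of the dimethylcarbinol, with iodide catalysis to make up for the low nucleophilicity of a tertiary alkoxide; the benzyl ether shields the alcohol during the later acylation and acid chloride steps and falls in the final hydrogenolysis.

Step 6
Reactants: 10 1,3-bis(benzyloxy)-2-[3-(benzyloxy)-3-methylbutyl]-5-bromobenzene
Product: 11 3,5-bis(benzyloxy)-4-[3-(benzyloxy)-3-methylbutyl]phenol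
Conditions: Pd2(dba)3 (2 mol %), t-BuXPhos (8 mol %), KOH (3 equiv), 1,4-dioxane/H2O 1:1, 100 °C; then aq. citric acid
Reagents that add atoms: potassium hydroxide, [K+].[OH-]
Why: Palladium-catalysed hydroxylation of an aryl bromide (C–O cross-coupling with hydroxide and a bulky biarylphosphine), well suited to this bromide flanked by two ring hydrogens; benzyl ethers are stable to hot aqueous KOH.

Step 7
Reactants: 11 3,5-bis(benzyloxy)-4-[3-(benzyloxy)-3-methylbutyl]phenol
Product: 13 2,4-bis(benzyloxy)-3-[3-(benzyloxy)-3-methylbutyl]-6-hydroxybenzaldehyde, via hydroxymethylphenol 12 (not isolated)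
Conditions: MgCl2, Et3N, (CH2O)n, MeCN, reflux; then aq. citric acid
Reagents that add atoms: paraformaldehyde (formaldehyde), C=O
Why: Magnesium-phenoxide-directed ortho-formylation (Casnati–Skattebøl reaction): chelated formaldehyde is delivered ortho to the phenoxide and a second formaldehyde oxidises the hydroxymethyl group by hydride transfer; the two free ring positions are equivalent by symmetry and the para position is blocked, so a single aldehyde should result.

Step 8
Reactants: 13 2,4-bis(benzyloxy)-3-[3-(benzyloxy)-3-methylbutyl]-6-hydroxybenzaldehyde; 14 4-(benzyloxy)benzoyl chloride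
Product: 15 3,5-bis(benzyloxy)-4-[3-(benzyloxy)-3-methylbutyl]-2-formylphenyl 4-(benzyloxy)benzoate
Conditions: Et3N, DMAP (cat.), CH2Cl2, 0 °C to rt
Reagents that add atoms: none
Why: DMAP-catalysed O-acylation of a phenol by an aroyl chloride, which sets the O1–C2 bond of the later ring C and brings in ring B; the phenol is the only free hydroxyl in the molecule.

Step 9
Reactants: 15 3,5-bis(benzyloxy)-4-[3-(benzyloxy)-3-methylbutyl]-2-formylphenyl 4-(benzyloxy)benzoate
Product: 16 2,4-bis(benzyloxy)-6-{[4-(benzyloxy)benzoyl]oxy}-3-[3-(benzyloxy)-3-methylbutyl]benzoic acid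
Conditions: NaClO2, NaH2PO4, 2-methyl-2-butene, t-BuOH/THF/H2O, 0 °C to rt
Reagents that add atoms: sodium chlorite, [Na+].[O-]Cl=O
Why: Pinnick oxidation of the aldehyde to the acid at about pH 4, where the aryl ester is not hydrolysed, with 2-methyl-2-butene trapping HOCl before it can chlorinate the electron-rich ring.

Step 10
Reactants: 16 2,4-bis(benzyloxy)-6-{[4-(benzyloxy)benzoyl]oxy}-3-[3-(benzyloxy)-3-methylbutyl]benzoic acid; 17 methyltriphenylphosphonium bromide
Product: 20 3,5-bis(benzyloxy)-4-[3-(benzyloxy)-3-methylbutyl]-2-[2-(triphenylphosphoranylidene)acetyl]phenyl 4-(benzyloxy)benzoate, via acid chloride 18 (not isolated), via acylphosphonium chloride 19 (not isolated)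
Conditions: 1-chloro-N,N,2-trimethylprop-1-en-1-amine (1.05 equiv), CH2Cl2, 0 °C to rt, concentrate; then add to Ph3P=CH2 (2.0 equiv, from 17 and n-BuLi, THF, 0 °C) at −78 °C, warm to 0 °C; filter, concentrate
Reagents that add atoms: none
Why: Acylation of methylenetriphenylphosphorane by an acid chloride with transylidation (Bestmann procedure): the first equivalent of ylide is C-acylated to phosphonium salt 19 and the second deprotonates it to the stabilised ylide, the acid chloride being far more electrophilic than the aryl ester at −78 °C and its neutral formation with the α-chloroenamine sparing the tertiary benzyl ether.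

Step 11
Reactants: 20 3,5-bis(benzyloxy)-4-[3-(benzyloxy)-3-methylbutyl]-2-[2-(triphenylphosphoranylidene)acetyl]phenyl 4-(benzyloxy)benzoate
Product: 22 5,7-bis(benzyloxy)-6-[3-(benzyloxy)-3-methylbutyl]-2-[4-(benzyloxy)phenyl]-4H-chromen-4-one, via oxaphosphetane 21 (not isolated)
Conditions: toluene (0.01 M), reflux
Reagents that add atoms: none
Why: On heating, the nucleophilic ylide carbon (the future C3) should add to the neighbouring aryl ester carbonyl (the future C2), and the ring-fused oxaphosphetane 21 should collapse with loss of Ph3PO to leave the C2=C3 enol-ether double bond. The closest known reaction type is the intramolecular Wittig olefination of ester carbonyls by ortho-acyloxyphenacylidene phosphoranes, an established entry to chromones and flavones. Ring C closes by a 6-exo-trig attack of carbon on the ester C=O; the O1–C2 bond is already present as the ester linkage, so the ring is closed at carbon and not at oxygen. No stereocentre is formed. The step needs chemoselectivity for intramolecular olefination over acyl transfer from the ester of one molecule to the ylide of another, which the ortho placement of the two partners, the six-membered geometry and high dilution should secure. Regiochemistry (6- versus 8-substitution) is not in question, because the ester oxygen is the single phenol oxygen of symmetric phenol 11, para to the side chain.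

Step 12
Reactants: 22 5,7-bis(benzyloxy)-6-[3-(benzyloxy)-3-methylbutyl]-2-[4-(benzyloxy)phenyl]-4H-chromen-4-one
Product: 24 5,7-bis(benzyloxy)-6-[3-(benzyloxy)-3-methylbutyl]-2-[4-(benzyloxy)phenyl]-3-hydroxy-4H-chromen-4-one, via epoxide 23 (not isolated)
Conditions: dimethyldioxirane (acetone solution, 3 equiv), CH2Cl2, 0 °C to rt; then p-TsOH·H2O (5 mol %), CH2Cl2, 0 °C
Reagents that add atoms: dimethyldioxirane, CC1(C)OO1
Why: Epoxidation of the C2=C3 enol-ether double bond by dimethyldioxirane and acid-catalysed opening of the epoxide at C2 (cation stabilised by O1 and ring B) with loss of the C3 proton, the established flavone-to-flavonol oxidation; the benzyl ethers should survive short exposure to the neutral oxidant and to the trace of acid, since no free hydroxyl is present to cyclise.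

Step 13
Reactants: 24 5,7-bis(benzyloxy)-6-[3-(benzyloxy)-3-methylbutyl]-2-[4-(benzyloxy)phenyl]-3-hydroxy-4H-chromen-4-one
Product: 25 3,5,7-trihydroxy-6-(3-hydroxy-3-methylbutyl)-2-(4-hydroxyphenyl)-4H-chromen-4-one
Conditions: H2 (1 atm), Pd(OH)2/C, THF/MeOH 1:1, rt
Reagents that add atoms: none
Why: Catalytic hydrogenolysis should cleave all four benzylic C–O bonds, aryl and tertiary alkyl alike, under neutral conditions, so the tertiary alcohol cannot cyclise onto a neighbouring phenol and the flavonol core is not reduced at ambient pressure.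

**Compound list**

1 | 4-bromo-2,6-difluorobenzaldehyde | O=Cc1c(F)cc(Br)cc1F | starting material
2 | benzyl alcohol | OCc1ccccc1 | starting material
3 | 2-(benzyloxy)-4-bromo-6-fluorobenzaldehyde (formed in the flask) | O=Cc1c(F)cc(Br)cc1OCc1ccccc1 | intermediate
4 | 2,6-bis(benzyloxy)-4-bromobenzaldehyde | O=Cc1c(OCc2ccccc2)cc(Br)cc1OCc1ccccc1 | intermediate
5 | ethyl (triphenylphosphoranylidene)acetate | CCOC(=O)C=P(c1ccccc1)(c1ccccc1)c1ccccc1 | starting material
6 | ethyl (2E)-3-[2,6-bis(benzyloxy)-4-bromophenyl]prop-2-enoate | CCOC(=O)/C=C/c1c(OCc2ccccc2)cc(Br)cc1OCc1ccccc1 | intermediate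
7 | ethyl 3-[2,6-bis(benzyloxy)-4-bromophenyl]propanoate | CCOC(=O)CCc1c(OCc2ccccc2)cc(Br)cc1OCc1ccccc1 | intermediate
8 | 4-[2,6-bis(benzyloxy)-4-bromophenyl]butan-2-one (formed in the flask) | CC(=O)CCc1c(OCc2ccccc2)cc(Br)cc1OCc1ccccc1 | intermediate
9 | 4-[2,6-bis(benzyloxy)-4-bromophenyl]-2-methylbutan-2-ol | CC(C)(O)CCc1c(OCc2ccccc2)cc(Br)cc1OCc1ccccc1 | intermediate
10 | 1,3-bis(benzyloxy)-2-[3-(benzyloxy)-3-methylbutyl]-5-bromobenzene | CC(C)(OCc1ccccc1)CCc1c(OCc2ccccc2)cc(Br)cc1OCc1ccccc1 | intermediate
11 | 3,5-bis(benzyloxy)-4-[3-(benzyloxy)-3-methylbutyl]phenol | CC(C)(OCc1ccccc1)CCc1c(OCc2ccccc2)cc(O)cc1OCc1ccccc1 | intermediate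
12 | 3,5-bis(benzyloxy)-4-[3-(benzyloxy)-3-methylbutyl]-2-(hydroxymethyl)phenol (formed in the flask) | CC(C)(OCc1ccccc1)CCc1c(OCc2ccccc2)cc(O)c(CO)c1OCc1ccccc1 | intermediate
13 | 2,4-bis(benzyloxy)-3-[3-(benzyloxy)-3-methylbutyl]-6-hydroxybenzaldehyde | CC(C)(OCc1ccccc1)CCc1c(OCc2ccccc2)cc(O)c(C=O)c1OCc1ccccc1 | intermediate
14 | 4-(benzyloxy)benzoyl chloride | O=C(Cl)c1ccc(OCc2ccccc2)cc1 | starting material
15 | 3,5-bis(benzyloxy)-4-[3-(benzyloxy)-3-methylbutyl]-2-formylphenyl 4-(benzyloxy)benzoate | CC(C)(OCc1ccccc1)CCc1c(OCc2ccccc2)cc(OC(=O)c2ccc(OCc3ccccc3)cc2)c(C=O)c1OCc1ccccc1 | intermediate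
16 | 2,4-bis(benzyloxy)-6-{[4-(benzyloxy)benzoyl]oxy}-3-[3-(benzyloxy)-3-methylbutyl]benzoic acid | CC(C)(OCc1ccccc1)CCc1c(OCc2ccccc2)cc(OC(=O)c2ccc(OCc3ccccc3)cc2)c(C(=O)O)c1OCc1ccccc1 | intermediate
17 | methyltriphenylphosphonium bromide | C[P+](c1ccccc1)(c1ccccc1)c1ccccc1.[Br-] | starting material
18 | 2,4-bis(benzyloxy)-6-{[4-(benzyloxy)benzoyl]oxy}-3-[3-(benzyloxy)-3-methylbutyl]benzoyl chloride (formed in the flask) | CC(C)(OCc1ccccc1)CCc1c(OCc2ccccc2)cc(OC(=O)c2ccc(OCc3ccccc3)cc2)c(C(=O)Cl)c1OCc1ccccc1 | intermediate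
19 | (2-{2,4-bis(benzyloxy)-6-{[4-(benzyloxy)benzoyl]oxy}-3-[3-(benzyloxy)-3-methylbutyl]phenyl}-2-oxoethyl)triphenylphosphonium chloride (formed in the flask) | CC(C)(OCc1ccccc1)CCc1c(OCc2ccccc2)cc(OC(=O)c2ccc(OCc3ccccc3)cc2)c(C(=O)C[P+](c2ccccc2)(c2ccccc2)c2ccccc2)c1OCc1ccccc1.[Cl-] | intermediate
20 | 3,5-bis(benzyloxy)-4-[3-(benzyloxy)-3-methylbutyl]-2-[2-(triphenylphosphoranylidene)acetyl]phenyl 4-(benzyloxy)benzoate | CC(C)(OCc1ccccc1)CCc1c(OCc2ccccc2)cc(OC(=O)c2ccc(OCc3ccccc3)cc2)c(C(=O)C=P(c2ccccc2)(c2ccccc2)c2ccccc2)c1OCc1ccccc1 | intermediate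
21 | 1,2-oxaphosphetane fused across C2–C3 of the chroman-4-one, with PPh3 on C3 and the P–O oxygen on C2 (racemic, cis-fused; formed in the flask) | CC(C)(OCc1ccccc1)CCc1c(OCc2ccccc2)cc2OC3(c4ccc(OCc5ccccc5)cc4)OP(c4ccccc4)(c4ccccc4)(c4ccccc4)C3C(=O)c2c1OCc1ccccc1 | intermediate
22 | 5,7-bis(benzyloxy)-6-[3-(benzyloxy)-3-methylbutyl]-2-[4-(benzyloxy)phenyl]-4H-chromen-4-one | CC(C)(OCc1ccccc1)CCc1c(OCc2ccccc2)cc2oc(-c3ccc(OCc4ccccc4)cc3)cc(=O)c2c1OCc1ccccc1 | intermediate
23 | 2,3-epoxide of flavone 22 (2,3-epoxychroman-4-one; racemic; formed in the flask) | CC(C)(OCc1ccccc1)CCc1c(OCc2ccccc2)cc2OC3(c4ccc(OCc5ccccc5)cc4)OC3C(=O)c2c1OCc1ccccc1 | intermediate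
24 | 5,7-bis(benzyloxy)-6-[3-(benzyloxy)-3-methylbutyl]-2-[4-(benzyloxy)phenyl]-3-hydroxy-4H-chromen-4-one | CC(C)(OCc1ccccc1)CCc1c(OCc2ccccc2)cc2oc(-c3ccc(OCc4ccccc4)cc3)c(O)c(=O)c2c1OCc1ccccc1 | intermediate
25 | 3,5,7-trihydroxy-6-(3-hydroxy-3-methylbutyl)-2-(4-hydroxyphenyl)-4H-chromen-4-one (no stereocentre) | CC(C)(O)CCc1c(O)cc2oc(-c3ccc(O)cc3)c(O)c(=O)c2c1O | target

**Step count**

Total steps: 13. Longest linear sequence: 13 steps, from 1 to 25.

**Steps most likely to fail and fallbacks**

Step 11 (key step). Ring closure could lose out to acyl transfer between molecules, or addition of the stabilised ylide to the electron-rich, hindered ester carbonyl could be so slow that thermal breakdown takes over. The fallback forms the same C2–C3 bond at the enolate level. It sets out from acid 16 and comes back at flavone 22. Acid chloride 18, made from 16 as in step 10, would be methylated with Me2CuLi (THF, −78 °C) to the methyl ketone 2-acetyl-3,5-bis(benzyloxy)-4-[3-(benzyloxy)-3-methylbutyl]phenyl 4-(benzyloxy)benzoate F1. KOt-Bu in THF should then effect Baker–Venkataraman transfer of the aroyl group from oxygen to the enolate carbon to give the 1,3-diketone F2. Cyclodehydration with catalytic camphorsulfonic acid in warm toluene should then give 22.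

Step 10. The unstabilised ylide could attack the aryl ester (acyl transfer with loss of the aroyl group), or the product ylide could be acylated a second time. The fallback builds the phosphorane without a strongly nucleophilic ylide ever meeting the aryl ester. It sets out from acid 16 and comes back at phosphorane 20. Acid chloride 18, made from 16 as in step 10, would be treated with CH2N2 and Et3N (Et2O, 0 °C) to give the diazoketone 3,5-bis(benzyloxy)-4-[3-(benzyloxy)-3-methylbutyl]-2-(diazoacetyl)phenyl 4-(benzyloxy)benzoate F3. One equivalent of HBr (48% aq., THF, 0 °C) should convert it, with loss of nitrogen, into the bromomethyl ketone F4. PPh3 in toluene at rt should give the phosphonium bromide F5. Shaking a CH2Cl2 solution of this salt with aq. Na2CO3 should deliver 20.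

Step 12. Oxygen transfer to the electron-poor C2=C3 bond could be slower than oxidation at the benzylic C–H bonds of the benzyl ethers or on ring A. The fallback is an anionic sequence that sets out from flavone 22 and comes back at flavonol 24. Deprotonation at C3 with LiN(i-Pr)2 (THF, −78 °C) would give the 3-lithioflavone F6. Trapping with B(OMe)3 would give the dimethyl boronate F7, and oxidation with H2O2/AcOH should give 24.

**Further compounds**

F1 | step 11 | 2-acetyl-3,5-bis(benzyloxy)-4-[3-(benzyloxy)-3-methylbutyl]phenyl 4-(benzyloxy)benzoate | CC(C)(OCc1ccccc1)CCc1c(OCc2ccccc2)cc(OC(=O)c2ccc(OCc3ccccc3)cc2)c(C(C)=O)c1OCc1ccccc1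
F2 | step 11 | 1-{2,4-bis(benzyloxy)-3-[3-(benzyloxy)-3-methylbutyl]-6-hydroxyphenyl}-3-[4-(benzyloxy)phenyl]propane-1,3-dione | CC(C)(OCc1ccccc1)CCc1c(OCc2ccccc2)cc(O)c(C(=O)CC(=O)c2ccc(OCc3ccccc3)cc2)c1OCc1ccccc1
F3 | step 10 | 3,5-bis(benzyloxy)-4-[3-(benzyloxy)-3-methylbutyl]-2-(diazoacetyl)phenyl 4-(benzyloxy)benzoate | CC(C)(OCc1ccccc1)CCc1c(OCc2ccccc2)cc(OC(=O)c2ccc(OCc3ccccc3)cc2)c(C(=O)C=[N+]=[N-])c1OCc1ccccc1
F4 | step 10 | 3,5-bis(benzyloxy)-4-[3-(benzyloxy)-3-methylbutyl]-2-(bromoacetyl)phenyl 4-(benzyloxy)benzoate | CC(C)(OCc1ccccc1)CCc1c(OCc2ccccc2)cc(OC(=O)c2ccc(OCc3ccccc3)cc2)c(C(=O)CBr)c1OCc1ccccc1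
F5 | step 10 | (2-{2,4-bis(benzyloxy)-6-{[4-(benzyloxy)benzoyl]oxy}-3-[3-(benzyloxy)-3-methylbutyl]phenyl}-2-oxoethyl)triphenylphosphonium bromide | CC(C)(OCc1ccccc1)CCc1c(OCc2ccccc2)cc(OC(=O)c2ccc(OCc3ccccc3)cc2)c(C(=O)C[P+](c2ccccc2)(c2ccccc2)c2ccccc2)c1OCc1ccccc1.[Br-]
F6 | step 12 | 5,7-bis(benzyloxy)-6-[3-(benzyloxy)-3-methylbutyl]-2-[4-(benzyloxy)phenyl]-3-lithio-4H-chromen-4-one | CC(C)(OCc1ccccc1)CCc1c(OCc2ccccc2)cc2oc(-c3ccc(OCc4ccccc4)cc3)c([Li])c(=O)c2c1OCc1ccccc1
F7 | step 12 | dimethyl {5,7-bis(benzyloxy)-6-[3-(benzyloxy)-3-methylbutyl]-2-[4-(benzyloxy)phenyl]-4-oxo-4H-chromen-3-yl}boronate | CC(C)(OCc1ccccc1)CCc1c(OCc2ccccc2)cc2oc(-c3ccc(OCc4ccccc4)cc3)c(B(OC)OC)c(=O)c2c1OCc1ccccc1
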